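**Retrosynthetic overview**

1. Isouvarinol ⇒ C2–phenyl disconnection: an enantioselective palladium-catalysed 1,4-phenylation that dearomatises the γ-pyrone ring of a fully C-benzylated 5,7-dihydroxychromone and sets C2 (S) in the last step.
2. That chromone ⇒ C8–CH2 and C6–CH2 disconnections: two ortho-quinone-methide benzylations of commercial 5,7-dihydroxychromone, C8 first (bond-fixation bias of the still-aromatic chromone), then C6 (the only site left).
3. The C8 side-chain donor ⇒ aryl–CH2 Suzuki disconnection: 5-(chloromethyl)salicylaldehyde + 2-hydroxyphenylboronic acid, then aldehyde reduction.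
4. Ring order: no ring is built. Rings A and C are bought together as the aromatic chromone, and ring B (the C2 phenyl) arrives last with the stereocentre. No protecting groups are used.

Assumption: (R)-t-BuPyOx is taken to deliver phenyl to the C2 Re face (giving 2S), the mirror image of the (S)-ligand/(R)-flavanone pairing; if the sense proves opposite, the (S)-ligand is used.

**Route**

Step 1
Reactants: 1 benzylic chloride 5-(chloromethyl)-2-hydroxybenzaldehyde; 2 (2-hydroxyphenyl)boronic acid (1.5 equiv)
Product: 3 aldehyde 2-hydroxy-5-(2-hydroxybenzyl)benzaldehyde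
Conditions: PdCl2(dppf) (3 mol%), K2CO3 (3 equiv), degassed THF/H2O 10:1, 65 °C, 1 added last in portions; 1 M HCl work-up
Reagents that add atoms: none
Why: Suzuki–Miyaura cross-coupling of a benzylic chloride, in which zerovalent palladium inserts into the benzylic C–Cl bond and the boron atom fixes the ortho link of the diarylmethane that a Friedel–Crafts reaction on phenol would give only as an ortho/para mixture; no stereocentre is formed.

Step 2
Reactants: 3 aldehyde 2-hydroxy-5-(2-hydroxybenzyl)benzaldehyde
Product: 4 salicyl-type alcohol 2-(hydroxymethyl)-4-(2-hydroxybenzyl)phenol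
Conditions: NaBH4 (1.0 equiv), MeOH, 0 °C, 30 min; sat. NH4Cl quench (no strong acid)
Reagents that add atoms: none
Why: Chemoselective borohydride reduction of the aryl aldehyde to the benzylic alcohol, which leaves the phenols and the diarylmethane untouched and provides the ortho-hydroxybenzyl alcohol needed as a quinone-methide precursor; no stereocentre is formed.

Step 3
Reactants: 4 salicyl-type alcohol 2-(hydroxymethyl)-4-(2-hydroxybenzyl)phenol; 5 chromone 5,7-dihydroxy-4H-chromen-4-one (3 equiv, excess recovered)
Product: 7 C8-benzylated chromone 5,7-dihydroxy-8-[2-hydroxy-5-(2-hydroxybenzyl)benzyl]-4H-chromen-4-one, via ortho-quinone methide 6 (not isolated)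
Conditions: p-TsOH·H2O (10 mol%), 1,4-dioxane, 80 °C, slow addition of 4 over 4 h
Reagents that add atoms: none
Why: Acid-catalysed dehydration of 4 gives the dearomatised ortho-quinone methide 6, which the phloroglucinol-type ring of 5 captures in a Friedel–Crafts-type conjugate addition with rearomatisation; C8 is expected to be preferred because the intact aromatic pyrone imposes naphthalene-like bond fixation (the 7-OH directs across the high-order C7–C8 bond like a 2-naphthol OH, and C8 is also para to the 5-OH), the same bias that puts Mannich electrophiles at C8 of 5,7-dihydroxyflavones, while excess 5 suppresses double benzylation; no stereocentre is formed.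

Step 4
Reactants: 7 C8-benzylated chromone 5,7-dihydroxy-8-[2-hydroxy-5-(2-hydroxybenzyl)benzyl]-4H-chromen-4-one; 8 salicyl alcohol (2-hydroxybenzyl alcohol, 1.5 equiv)
Product: 10 dibenzylated chromone 5,7-dihydroxy-6-(2-hydroxybenzyl)-8-[2-hydroxy-5-(2-hydroxybenzyl)benzyl]-4H-chromen-4-one, via ortho-quinone methide 9 (not isolated)
Conditions: p-TsOH·H2O (10 mol%), 1,4-dioxane, 80 °C, slow addition of 8, stopped at full conversion of 7
Reagents that add atoms: none
Why: The same ortho-quinone-methide Friedel–Crafts benzylation, now regiochemically unambiguous because C6 is the only unsubstituted carbon of the phloroglucinol-type ring and is far more nucleophilic than the monophenol rings of the side chain; no stereocentre is formed.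

Step 5
Reactants: 10 dibenzylated chromone 5,7-dihydroxy-6-(2-hydroxybenzyl)-8-[2-hydroxy-5-(2-hydroxybenzyl)benzyl]-4H-chromen-4-one; 11 phenylboronic acid (3 equiv)
Product: 12 isouvarinol (2S)-5,7-dihydroxy-6-(2-hydroxybenzyl)-8-[2-hydroxy-5-(2-hydroxybenzyl)benzyl]-2-phenylchroman-4-one
Conditions: Pd(OCOCF3)2 (10 mol%), (R)-t-BuPyOx [(R)-4-tert-butyl-2-(pyridin-2-yl)-4,5-dihydrooxazole] (12 mol%), NH4PF6 (30 mol%), H2O (5 equiv), ClCH2CH2Cl/CF3CH2OH 9:1, 60 °C; neutral work-up, Sephadex LH-20
Reagents that add atoms: none
Why: Palladium/pyridine-oxazoline-catalysed asymmetric conjugate addition of an arylboronic acid to a chromone (Stoltz-type 1,4-arylation), in which transmetalation gives a cationic phenyl complex of divalent palladium that inserts the C2=C3 bond of the weakly aromatic γ-pyrone from the C2 Re face under control of the tert-butyl oxazoline, and protonolysis of the palladium enolate by water releases the (2S)-flavanone, so the only stereocentre is set in the last step under non-basic conditions and cannot be scrambled afterwards.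

**Compound list**

1 | 5-(chloromethyl)-2-hydroxybenzaldehyde | O=Cc1cc(CCl)ccc1O | starting material
2 | (2-hydroxyphenyl)boronic acid | OB(O)c1ccccc1O | starting material
3 | 2-hydroxy-5-(2-hydroxybenzyl)benzaldehyde | O=Cc1cc(Cc2ccccc2O)ccc1O | intermediate
4 | 2-(hydroxymethyl)-4-(2-hydroxybenzyl)phenol | OCc1cc(Cc2ccccc2O)ccc1O | intermediate
5 | 5,7-dihydroxy-4H-chromen-4-one | O=c1ccoc2cc(O)cc(O)c12 | starting material
6 | 4-(2-hydroxybenzyl)-6-methylenecyclohexa-2,4-dien-1-one (ortho-quinone methide from 4) | O=C1C=CC(Cc2ccccc2O)=CC1=C | intermediate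
7 | 5,7-dihydroxy-8-[2-hydroxy-5-(2-hydroxybenzyl)benzyl]-4H-chromen-4-one | O=c1ccoc2c(Cc3cc(Cc4ccccc4O)ccc3O)c(O)cc(O)c12 | intermediate
8 | 2-hydroxybenzyl alcohol (salicyl alcohol) | OCc1ccccc1O | starting material
9 | 6-methylenecyclohexa-2,4-dien-1-one (ortho-quinone methide from 8) | C=C1C=CC=CC1=O | intermediate
10 | 5,7-dihydroxy-6-(2-hydroxybenzyl)-8-[2-hydroxy-5-(2-hydroxybenzyl)benzyl]-4H-chromen-4-one | O=c1ccoc2c(Cc3cc(Cc4ccccc4O)ccc3O)c(O)c(Cc3ccccc3O)c(O)c12 | intermediate
11 | phenylboronic acid | OB(O)c1ccccc1 | starting material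
12 | isouvarinol, (2S)-5,7-dihydroxy-6-(2-hydroxybenzyl)-8-[2-hydroxy-5-(2-hydroxybenzyl)benzyl]-2-phenylchroman-4-one | O=C1C[C@@H](c2ccccc2)Oc2c(Cc3cc(Cc4ccccc4O)ccc3O)c(O)c(Cc3ccccc3O)c(O)c21 | target

**Step count and risks**

Total steps: 5. Longest linear sequence: 5 (1 → 3 → 4 → 7 → 10 → 12).

Risk 1 (step 5, the dearomatising phenylation). The substrate is an electron-rich, chelated pentaphenol, outside the usual scope of the chromone arylation: it may be too poor an acceptor, too insoluble, or may bind the catalyst. The fallback sets out from 10 and comes back at 12. Peracetylation (Ac2O, pyridine, DMAP, 50 °C) gives the pentaacetate 5,7-diacetoxy-6-(2-acetoxybenzyl)-8-[2-acetoxy-5-(2-acetoxybenzyl)benzyl]-4H-chromen-4-one F4, an electron-poor, non-chelating chromone soluble in ClCH2CH2Cl. Its phenylation with 11 and the same Pd(OCOCF3)2/(R)-t-BuPyOx system gives the flavanone pentaacetate (2S)-5,7-diacetoxy-6-(2-acetoxybenzyl)-8-[2-acetoxy-5-(2-acetoxybenzyl)benzyl]-2-phenylchroman-4-one F5. Acid methanolysis (HCl in MeOH, 0 °C to rt; no base, to avoid retro-oxa-Michael racemisation) then returns to 12.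

Risk 2 (step 3, C8 versus C6). The C8 preference rests on analogy (bond fixation, Mannich behaviour of 5,7-dihydroxyflavones) and may be modest; the isomers are separable and assignable by HMBC from the chelated 5-OH. The fallback sets out from 5 and comes back at 10, bypassing 7, by inverting the order and changing the directing principle. Chromone 5 and salicyl alcohol 8 are heated with ZnCl2 (2 equiv) in dioxane at 100 °C, where the zinc chelate of the 5-oxido-4-keto unit should deliver the zinc-bound quinone methide 9 to the ortho carbon C6 (the chelation logic of high-ortho phenol–formaldehyde condensation). This gives 5,7-dihydroxy-6-(2-hydroxybenzyl)-4H-chromen-4-one F3. Benzylation of F3 with 4 under the step 3 conditions then has only C8 left and gives 10. Because the target needs the small benzyl at C6 and the large one at C8, whichever position reacts first decides which of the two orders is run.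

Risk 3 (step 1, Suzuki coupling). Under base, chloride 1 can ionise to a para-quinone methide and be hydrolysed or O-alkylated by phenoxides, and 2 can protodeboronate. The fallback sets out from 1 and comes back at 4. A base-free Friedel–Crafts alkylation of para-blocked 4-bromophenol (5 equiv, ZnCl2 10 mol%, MeNO2, 60 °C) can only attack ortho to its OH and gives 5-(5-bromo-2-hydroxybenzyl)-2-hydroxybenzaldehyde F1. NaBH4 in MeOH gives 4-bromo-2-[4-hydroxy-3-(hydroxymethyl)benzyl]phenol F2. Hydrodebromination (H2 1 atm, Pd/C, NaOAc, MeOH, rt, stopped at one equivalent of uptake) then gives 4.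

**Further compounds**

F1 | step 1 | 5-(5-bromo-2-hydroxybenzyl)-2-hydroxybenzaldehyde | O=Cc1cc(Cc2cc(Br)ccc2O)ccc1O
F2 | step 1 | 4-bromo-2-[4-hydroxy-3-(hydroxymethyl)benzyl]phenol | OCc1cc(Cc2cc(Br)ccc2O)ccc1O
F3 | step 3 | 5,7-dihydroxy-6-(2-hydroxybenzyl)-4H-chromen-4-one | O=c1ccoc2cc(O)c(Cc3ccccc3O)c(O)c12
F4 | step 5 | 5,7-diacetoxy-6-(2-acetoxybenzyl)-8-[2-acetoxy-5-(2-acetoxybenzyl)benzyl]-4H-chromen-4-one | O=c1ccoc2c(Cc3cc(Cc4ccccc4OC(C)=O)ccc3OC(C)=O)c(OC(C)=O)c(Cc3ccccc3OC(C)=O)c(OC(C)=O)c12
F5 | step 5 | (2S)-5,7-diacetoxy-6-(2-acetoxybenzyl)-8-[2-acetoxy-5-(2-acetoxybenzyl)benzyl]-2-phenylchroman-4-one | O=C1C[C@@H](c2ccccc2)Oc2c(Cc3cc(Cc4ccccc4OC(C)=O)ccc3OC(C)=O)c(OC(C)=O)c(Cc3ccccc3OC(C)=O)c(OC(C)=O)c21
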